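**Retrosynthetic overview**
- Target ⇐ removal of two benzyl ethers ⇐ protected chalcone-lactone ⇐ base-induced (E1cB) opening of a chromanone ring, which serves as the masked cinnamoyl ketone and masked 7-OH.
- Tricyclic lactone–chromanone ⇐ one-flask double annulation of a para-O-benzyl phloroacetophenone: chromanone ring by Kabbe condensation with 4-(benzyloxy)benzaldehyde, then the (4R)-lactone ring by carbene-catalysed oxidative [3+3] annulation with cinnamaldehyde.
- Para-O-benzyl phloroacetophenone ⇐ 2,4,6-trihydroxyacetophenone; the para ether is the regiocontrol element, because the lactone can then close only onto an oxygen ortho to the ketone.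
- Ring order: ring A and the two side-chain benzene rings are bought; the chromanone ring and the lactone ring are formed in the same operation (step 2); the chromanone ring is reopened in step 3.

Assumption: of the two commercial antipodes of the aminoindanol triazolium precatalyst, the (5aR,10bS) salt is taken to be the one that leaves the Re face of the cinnamoyl β-carbon open (needed for 4R); if the first run shows the opposite sense, the mirror-image salt is used.

**Step 1**
Reactants: 1 2,4,6-trihydroxyacetophenone
Product: 2 1-[4-(benzyloxy)-2,6-dihydroxyphenyl]ethan-1-one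
Conditions: BnBr (1.0 equiv), K2CO3 (1.0 equiv), DMF, 0 → 25 °C
Reagents that add atoms: benzyl bromide, BrCc1ccccc1
Why: Williamson etherification; the 4-OH is the most acidic phenol and the only one never hydrogen-bonded to the ketone, so one equivalent of base and halide alkylates it preferentially (dibenzyl ether and recovered 1 are separated by chromatography); no stereocenter is formed.

**Step 2**
Reactants: 2 1-[4-(benzyloxy)-2,6-dihydroxyphenyl]ethan-1-one; 3 4-(benzyloxy)benzaldehyde; 4 (E)-cinnamaldehyde
Product: 7 (4R)-5-(benzyloxy)-8-[4-(benzyloxy)phenyl]-4-phenyl-3,4,8,9-tetrahydro-2H,10H-pyrano[2,3-f]chromene-2,10-dione (both C8 epimers), via chalcone 5 (not isolated), via chromanone 6 (not isolated)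
Conditions: 3 (1.0 equiv), pyrrolidine (0.3 equiv), EtOH, 78 °C, then evaporate; then 4 (1.5 equiv), (5aR,10bS)-2-mesityl-5a,10b-dihydro-4H,6H-indeno[2,1-b][1,2,4]triazolo[4,3-d][1,4]oxazin-2-ium chloride (10 mol%), 3,3',5,5'-tetra-tert-butyl-4,4'-diphenoquinone (1.5 equiv), Cs2CO3 (0.5 equiv), 4 Å MS, toluene–THF, 25 °C
Reagents that add atoms: none
Why: Proposed new method: pyrrolidine-mediated Kabbe condensation (enamine aldol, dehydration to chalcone 5, oxa-Michael closure) builds chromanone 6, whose ring masks the enone and the second ortho-phenol; in the same flask the carbene converts 4, after two-electron oxidation of the Breslow intermediate by the diphenoquinone, into an α,β-unsaturated acyl azolium, the chelated C5 phenol of 6 attacks its β-carbon through C6 (its only ortho C–H; direct Michael addition or O-acylation followed by a Coates–Claisen-type [3,3] shift) and the same oxygen is then acylated, closing the lactone and releasing the carbene (formal [3+3] annulation; closest known chemistry: carbene-catalysed oxidative annulation of enals with naphthols, electron-rich phenols and 1,3-dicarbonyls, plus the classical Kabbe chromanone synthesis); the fused indane of the carbene shields one face so that C6 adds to the Re face of the β-carbon, which sets C4 as R, while the chromanone center is left as a mixture because step 3 destroys it.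

**Step 3**
Reactants: 7 (4R)-5-(benzyloxy)-8-[4-(benzyloxy)phenyl]-4-phenyl-3,4,8,9-tetrahydro-2H,10H-pyrano[2,3-f]chromene-2,10-dione
Product: 8 (4R)-5-(benzyloxy)-8-{(2E)-3-[4-(benzyloxy)phenyl]prop-2-enoyl}-7-hydroxy-4-phenyl-3,4-dihydro-2H-chromen-2-one
Conditions: LiN(SiMe3)2 (1.2 equiv), THF, −78 → −40 °C; then AcOH, −78 °C
Reagents that add atoms: none
Why: E1cB retro-oxa-Michael ring opening; the amide base removes a proton α to the chromanone ketone and the aryloxide is expelled, giving the lithium chelate of the (E)-ortho-hydroxychalcone as an irreversible sink for both C8 epimers, while no nucleophile is present to open the lactone (whose only other neighbouring oxygen, O5, is benzylated) and the non-acidic C4 center is untouched.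

**Step 4**
Reactants: 8 (4R)-5-(benzyloxy)-8-{(2E)-3-[4-(benzyloxy)phenyl]prop-2-enoyl}-7-hydroxy-4-phenyl-3,4-dihydro-2H-chromen-2-one
Product: 9 (4R)-5,7-dihydroxy-8-[(2E)-3-(4-hydroxyphenyl)prop-2-enoyl]-4-phenyl-3,4-dihydro-2H-chromen-2-one
Conditions: BCl3 (6 equiv), C6HMe5 (6 equiv), CH2Cl2, −78 °C; then H2O
Reagents that add atoms: none
Why: Lewis-acid ether cleavage using a cation scavenger (BCl3/pentamethylbenzene debenzylation); both aryl benzyl ethers are cleaved at −78 °C without touching the enone, the lactone or C4, and the boron chelate of the ortho-hydroxy ketone keeps the phenol from adding back to the enone.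

**Compound list**
1 | 2,4,6-trihydroxyacetophenone | CC(=O)c1c(O)cc(O)cc1O | starting material
2 | 1-[4-(benzyloxy)-2,6-dihydroxyphenyl]ethan-1-one | CC(=O)c1c(O)cc(OCc2ccccc2)cc1O | intermediate
3 | 4-(benzyloxy)benzaldehyde | O=Cc1ccc(OCc2ccccc2)cc1 | starting material
4 | (E)-cinnamaldehyde | O=C/C=C/c1ccccc1 | starting material
5 | (E)-1-[4-(benzyloxy)-2,6-dihydroxyphenyl]-3-[4-(benzyloxy)phenyl]prop-2-en-1-one | O=C(/C=C/c1ccc(OCc2ccccc2)cc1)c1c(O)cc(OCc2ccccc2)cc1O | intermediate
6 | racemic 7-(benzyloxy)-2-[4-(benzyloxy)phenyl]-5-hydroxy-2,3-dihydro-4H-chromen-4-one | O=C1CC(c2ccc(OCc3ccccc3)cc2)Oc2cc(OCc3ccccc3)cc(O)c12 | intermediate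
7 | (4R)-5-(benzyloxy)-8-[4-(benzyloxy)phenyl]-4-phenyl-3,4,8,9-tetrahydro-2H,10H-pyrano[2,3-f]chromene-2,10-dione, both C8 epimers (dihydrocoumarin lactone fused to a 2-aryl-chroman-4-one) | O=C1C[C@H](c2ccccc2)c2c(OCc3ccccc3)cc3OC(c4ccc(OCc5ccccc5)cc4)CC(=O)c3c2O1 | intermediate
8 | (4R)-5-(benzyloxy)-8-{(2E)-3-[4-(benzyloxy)phenyl]prop-2-enoyl}-7-hydroxy-4-phenyl-3,4-dihydro-2H-chromen-2-one | O=C1C[C@H](c2ccccc2)c2c(OCc3ccccc3)cc(O)c(C(=O)/C=C/c3ccc(OCc4ccccc4)cc3)c2O1 | intermediate
9 | (4R)-5,7-dihydroxy-8-[(2E)-3-(4-hydroxyphenyl)prop-2-enoyl]-4-phenyl-3,4-dihydro-2H-chromen-2-one | O=C1C[C@H](c2ccccc2)c2c(O)cc(O)c(C(=O)/C=C/c3ccc(O)cc3)c2O1 | target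

**Totals**
Total step count: 4. Longest linear sequence: 4 steps (1 → 2 → 7 → 8 → 9).

**Steps most likely to fail**

Step 2. The chelated phenol of 6 may be too weak a carbon nucleophile, or may be alkylated para to the hydroxyl where no lactone can close. The fallback sets out from 2 and comes back at 8; it builds the lactone first and never forms the chromanone. Compound 2 is symmetrical and each of its two ring C–H positions lies next to a free phenol, so the same carbene-catalysed oxidative annulation with 4 (1.0 equiv) can give only one lactone, (4R)-8-acetyl-5-(benzyloxy)-7-hydroxy-4-phenyl-3,4-dihydro-2H-chromen-2-one F1. Claisen–Schmidt condensation of F1 with 3 under BF3·OEt2 in dioxane (through the boron chelate of the ortho-hydroxy ketone, lactone left closed) then gives 8 directly.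

Step 3. The base may also deprotonate the lactone or trigger aldol-type side reactions of the enolate. The fallback sets out from 7 and comes back at 9; it deprotects first and opens the ring by a different mechanism. Hydrogenolysis of 7 (H2, Pd/C, EtOAc; no alkene is present at this stage) gives (4R)-5-hydroxy-8-(4-hydroxyphenyl)-4-phenyl-3,4,8,9-tetrahydro-2H,10H-pyrano[2,3-f]chromene-2,10-dione F2. Its free para-phenol lets the chromanone open through a quinone methide under a mild, non-nucleophilic base (Cs2CO3, dry DMF, 25 °C, then AcOH), which gives 9.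

Step 1. Mono-benzylation may give mixtures that are hard to separate. The fallback sets out from 1 and comes back at 2; it protects everything and then deprotects selectively. Exhaustive benzylation (BnBr, K2CO3, DMF, 60 °C) gives 1-[2,4,6-tris(benzyloxy)phenyl]ethan-1-one F3. Chelation-controlled cleavage with MgBr2·OEt2 (toluene–Et2O, 60 °C) then removes only the two benzyl ethers ortho to the ketone and returns 2.

**Further compounds**
F1 | step 2 | (4R)-8-acetyl-5-(benzyloxy)-7-hydroxy-4-phenyl-3,4-dihydro-2H-chromen-2-one | O=C1C[C@H](c2ccccc2)c2c(OCc3ccccc3)cc(O)c(C(C)=O)c2O1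
F2 | step 3 | (4R)-5-hydroxy-8-(4-hydroxyphenyl)-4-phenyl-3,4,8,9-tetrahydro-2H,10H-pyrano[2,3-f]chromene-2,10-dione, both C8 epimers | O=C1C[C@H](c2ccccc2)c2c(O)cc3OC(c4ccc(O)cc4)CC(=O)c3c2O1
F3 | step 1 | 1-[2,4,6-tris(benzyloxy)phenyl]ethan-1-one | CC(=O)c1c(OCc2ccccc2)cc(OCc2ccccc2)cc1OCc1ccccc1
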